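The vessel is a closed, stirred flask of constant volume at constant temperature, in which a solid substrate, undissolved at the start, meets partner and gives target.

| flask | solid substrate | partner | remark | time |
|---|---|---|---|---|
| north-east | 0.094 M | 1.2 equiv | run made earlier |  |
| south-west | 1.3 M | 1.2 equiv | run made earlier |  |
| alder | 0.12 M | 1.20 equiv |  | 5.0 h |
| elm | 0.25 M | 1.20 equiv |  | 5.0 h |
| larch | 0.50 M | 1.20 equiv |  | 5.0 h |
| birch | 1.0 M | 1.20 equiv |  | 5.0 h |
| maple | 2.0 M | 1.20 equiv |  | 5.0 h |

| run | time / h | target / % | solid substrate / % |
|---|---|---|---|
| north-east | 0.250 | 0 | 0 |
| north-east | 0.500 | 0 | 0.4 |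
| north-east | 0.833 | 0.9 | 0 |
| north-east | 1.33 | 2.3 | 0 |
| north-east | 2.00 | 3.7 | 1.1 |
| north-east | 4.00 | 8.5 | 0.6 |
| south-west | 0.250 | 0 | 71.0 |
| south-west | 0.500 | 0.4 | 49.4 |
| south-west | 0.833 | 1.8 | 27.2 |
| south-west | 1.33 | 8.1 | 3.5 |
| south-west | 2.00 | 18.6 | 0 |
| south-west | 4.00 | 45.7 | 0 |

(standard deviation of a reading: 0.5 percentage points)

- at the start none of the solid substrate is in solution
- a reading or a percentage of target counts all its forms, free or not
- the concentration of target that is asked is that of its free form alone
- "hardly changes" means that all values lie within two and a half points (for a concentration: within two and a half percent of the largest)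

- [target] (only what is free in solution) at the end for alder, elm, larch, birch, maple, in this order
- the shape of the row from first to last (hardly changes / rises, then falls / falls all the way / falls, then rises / rises all the way)

1. Partner: by hand, more partner can speed the flask, but both earlier runs and the new row hold it at 1.20 equiv, so the readings cannot tell us its effect. If one partner goes into each target, the solid substrate is the limiting reagent, since partner stands in excess, and the ceiling is its whole charge.

2. Time: by hand, a longer run gives more target, and the north-east run shows this. We extend its last stretch, from 2.00 h to 4.00 h, in a straight line to 5.0 h, which gives 10.9%.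

3. Loading: a strictly first-order flask would give the same percentage at any loading, yet at 4.00 h the south-west run reads 45.7% and the north-east run 8.5%, for 13.8 times the loading. We therefore define the loading exponent, the power of the loading that the percentage of target follows at a fixed time, and read it from these two runs as 0.640.

4. Row: [target] then goes as the loading to the power 1.64, which is positive, so our row rises all the way, from 0.0153 M in alder to 1.54 M in maple. These figures count target in all its forms, and maple's 77.2% is reckoned for a loading above those of both earlier runs.

The forecast gives 0.015 M, 0.059 M, 0.18 M, 0.51 M and 1.29 M, lower at maple than our figure, a row whose shape it gives as rises all the way, and says "The row rises throughout".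

The flasks give 0.0175 M, 0.0641 M, 0.195 M, 0.508 M and 0.876 M, a row that rises all the way.

    starting material ⇌ intermediate A (K = 1.05, k = 0.0884 min⁻¹)
    partner + intermediate A ⇌ intermediate B (K = 11.6 M⁻¹, k = 0.00970 M⁻¹ min⁻¹)
    intermediate B → intermediate C (k = 0.108 min⁻¹)
    partner + intermediate B → intermediate D (k = 0.0156 M⁻¹ min⁻¹)
    intermediate D → side product (k = 0.0561 min⁻¹)
    intermediate C → target (k = 0.0262 min⁻¹)
    crystals ⇌ target, rate k7*(cs7 - [target]) while solid is left; crystals form when [target] > cs7 (solubility = 0.870 M, k = 0.442 min⁻¹)
    solid substrate ⇌ starting material, rate k8*(cs8 - [starting material]) while solid is left; crystals form when [starting material] > cs8 (solubility = 0.740 M, k = 0.0423 min⁻¹)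

In maple, free [target] is 0.876 M, which is the 54.1% of target less the 10.3% of crystals counted in it, taken on 2.0 M, and it lies close to the crystal limit of 0.87 M. The loading exponent, carried from birch's 50.8% of target to maple, gives 79.2%, and maple holds 54.1%, crystals counted.

The readings come from a simulation on assumed constants.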